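**Retrosynthetic overview**

1. Target ⇒ one cationic cascade on a monocyclic bromohydrin diene: Br+ on the prenyl alkene, C–C closure by the exocyclic methylene (ring B, the bromocyclohexane), 1,2-hydride shift, then ether closure across ring A (the 7-oxabicyclo[2.2.1]heptane). Ring B forms first, ring A second, in the same flask.
2. Cascade substrate ⇒ cross-metathesis of a terminal-alkene bromohydrin with 2-methylbut-2-ene.
3. Bromohydrin ⇒ NBS/H2O on the ring alkene of a limonene-derived triene. The C4 centre sets C1 and C2; these later dictate the sense of the oxabicycle after C4 is erased by the hydride shift.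
4. Triene ⇒ (S)-limonene + allyl bromide by allylic lithiation.

Assumption: the biosynthesis is taken to be a bromonium-initiated cyclisation of a β-bisabolene-type precursor (exocyclic methylene onto the bromonium), a 1,2-hydride shift and 1,4-ether closure.
Assumption: the (R)-configured catalyst in step 4 is written as the one that gives the (S)-C–Br centre; if the sense of induction is the opposite, its enantiomer is used.

**Step 1**
Reactants: 1 (S)-(−)-limonene; 2 allyl bromide
Product: 4 (4S)-4-(hexa-1,5-dien-2-yl)-1-methylcyclohex-1-ene, via limonen-10-yllithium 3 (not isolated)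
Conditions: n-BuLi, TMEDA, hexane, 25 °C, 24 h; then 2, THF, −78 → 0 °C
Reagents that add atoms: none
Why: Allylic lithiation of limonene by n-BuLi·TMEDA occurs at the isopropenyl methyl and gives a 2-substituted allyllithium with two identical CH2 termini, whose SN2 alkylation (the same coupling that turns limonene into β-bisabolene with prenyl bromide) extends the chain without touching the C4 stereocentre.

**Step 2**
Reactants: 4 (4S)-4-(hexa-1,5-dien-2-yl)-1-methylcyclohex-1-ene
Product: 6 (1R,2R,4S)-2-bromo-4-(hexa-1,5-dien-2-yl)-1-methylcyclohexan-1-ol, via ring bromonium ion 5 (not isolated)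
Conditions: NBS (1.0 equiv), acetone–H2O (4:1), 0 °C, dark
Reagents that add atoms: N-bromosuccinimide, O=C1CCC(=O)N1Br; water, O
Why: Bromohydrin formation (electrophilic anti addition) is selective for the trisubstituted ring alkene over the 1,1-disubstituted and monosubstituted ones, and Markovnikov, trans-diaxial (Fürst–Plattner) opening of the bromonium by water with the side chain equatorial gives, as with limonene itself, the diaxial bromohydrin, so C1 and C2 are set by C4.

**Step 3**
Reactants: 6 (1R,2R,4S)-2-bromo-4-(hexa-1,5-dien-2-yl)-1-methylcyclohexan-1-ol; 7 2-methylbut-2-ene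
Product: 8 (1R,2R,4S)-2-bromo-1-methyl-4-(6-methylhepta-1,5-dien-2-yl)cyclohexan-1-ol
Conditions: second-generation Grubbs catalyst (H2IMes)(PCy3)Cl2Ru=CHPh (3 mol %), 7 (20 equiv), CH2Cl2, 40 °C
Reagents that add atoms: none
Why: Olefin cross-metathesis converts the terminal vinyl group into the prenyl terminus while the 1,1-disubstituted alkene, the tertiary alcohol and the secondary bromide are inert to the ruthenium carbene, and no stereocentre is touched.

**Step 4**
Reactants: 8 (1R,2R,4S)-2-bromo-1-methyl-4-(6-methylhepta-1,5-dien-2-yl)cyclohexan-1-ol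
Product: 12 (1R,2R,4S)-2-bromo-4-[(1S,4S)-4-bromo-3,3-dimethylcyclohexyl]-1-methyl-7-oxabicyclo[2.2.1]heptane, via side-chain bromonium ion 9 (not isolated), via ring-B tertiary cation 10 (not isolated), via ring-A tertiary cation 11 (not isolated)
Conditions: DBDMH (0.6 equiv), (R)-3,3′-bis(2,4,6-triisopropylphenyl)-BINOL N-triflylthiophosphoramide (10 mol %), PhMe–CH2Cl2, −78 °C; then HFIP, −40 → 0 °C
Reagents that add atoms: 1,3-dibromo-5,5-dimethylhydantoin, CC1(C)N(Br)C(=O)N(Br)C1=O
Why: Proposed new method: catalyst-bound Br+ adds to the most electron-rich (prenyl) alkene on the face chosen by the catalyst (the substrate has no bias; this sets C4′), the exocyclic methylene closes ring B through a chair with Br equatorial, the ring-B cation takes the ring-A methine hydrogen by a 1,2-shift onto its axial face (large substituent equatorial and trans to Br; this sets C1′), and the relocated cation is trapped across ring A by the C1 hydroxyl, so that C1 and C2 from step 2 fix the sense of the oxabicycle with Br anti to the oxygen bridge, the HFIP stage with the strongly acidic catalyst returning any E1 alkenes to the cation manifold; the closest known reaction types are the catalytic asymmetric bromonium-induced cyclisation of geranyl arenes with DBDMH and a chiral BINOL thiophosphoramide and the acid-mediated conversion of α-terpineol into 1,4-cineole by hydride shift and ether closure.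

**Compound list**

1 | (S)-(−)-limonene, (4S)-1-methyl-4-(prop-1-en-2-yl)cyclohex-1-ene | CC1=CC[C@H](CC1)C(C)=C | starting material
2 | allyl bromide (3-bromoprop-1-ene) | C=CCBr | starting material
3 | limonen-10-yllithium, {2-[(1S)-4-methylcyclohex-3-en-1-yl]prop-2-en-1-yl}lithium | CC1=CC[C@H](CC1)C(=C)C[Li] | intermediate
4 | (4S)-4-(hexa-1,5-dien-2-yl)-1-methylcyclohex-1-ene | CC1=CC[C@H](CC1)C(=C)CCC=C | intermediate
5 | ring bromonium ion of 4 (Br+ bridging C1–C2 on the face trans to the side chain) | C[C@]12CC[C@@H](C[C@H]1[Br+]2)C(=C)CCC=C | intermediate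
6 | (1R,2R,4S)-2-bromo-4-(hexa-1,5-dien-2-yl)-1-methylcyclohexan-1-ol (OH and Br trans-diaxial, OH cis to the side chain) | C[C@@]1(O)CC[C@@H](C[C@H]1Br)C(=C)CCC=C | intermediate
7 | 2-methylbut-2-ene | CC=C(C)C | starting material
8 | (1R,2R,4S)-2-bromo-1-methyl-4-(6-methylhepta-1,5-dien-2-yl)cyclohexan-1-ol | C[C@@]1(O)CC[C@@H](C[C@H]1Br)C(=C)CCC=C(C)C | intermediate
9 | side-chain bromonium ion of 8 (Br+ bridging the former prenyl alkene, CH carbon S) | C[C@@]1(O)CC[C@@H](C[C@H]1Br)C(=C)CC[C@@H]2[Br+]C2(C)C | intermediate
10 | ring-B tertiary cation, (4S)-4-bromo-1-[(1S,3R,4R)-3-bromo-4-hydroxy-4-methylcyclohexyl]-3,3-dimethylcyclohexan-1-ylium | C[C@@]1(O)CC[C@@H](C[C@H]1Br)[C+]2CC[C@H](Br)C(C)(C)C2 | intermediate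
11 | ring-A tertiary cation, (3R,4R)-3-bromo-1-[(1S,4S)-4-bromo-3,3-dimethylcyclohexyl]-4-hydroxy-4-methylcyclohexan-1-ylium | C[C@@]1(O)CC[C+](C[C@H]1Br)[C@H]2CC[C@H](Br)C(C)(C)C2 | intermediate
12 | (1R,2R,4S)-2-bromo-4-[(1S,4S)-4-bromo-3,3-dimethylcyclohexyl]-1-methyl-7-oxabicyclo[2.2.1]heptane (Br on C2 anti to the oxygen bridge; ring-B substituents trans-diequatorial) | CC1(C)C[C@@H]([C@@]23CC[C@@](C)(O2)[C@H](Br)C3)CC[C@@H]1Br | target

**Step count and risk**

Total steps: 4. Longest linear sequence: 4.

The three steps most likely to fail are steps 4, 1 and 2.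

Step 4 carries most of the risk, for three reasons.
- The ring-B cation 10 can be trapped directly by the cis hydroxyl (a 1,8-cineole-type spiro ether) or lose a proton instead of taking the hydride. Direct trapping is expected to be slowed because it would place oxygen or ring A syn-axial to a methyl of the gem-dimethyl group, but this is untested.
- The C4′ centre depends wholly on the catalyst. With poor control the product is a mixture of 12 and its 1′,4′-bis-epimer; these are diastereomers and would have to be separated.
- Br+ could also attack the 1,1-disubstituted alkene.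

The fallback sets out from 8 and changes the electrophile. Hg(OTf)2 bound to a chiral bis(oxazoline) in MeNO2 at −20 °C starts the same cyclisation, hydride shift and ether closure from a mercurinium ion, which is more selective for the prenyl alkene and has no basic counter-ion. KBr work-up gives the organomercurial bromo{(1S,4S)-4-[(1R,2R,4S)-2-bromo-1-methyl-7-oxabicyclo[2.2.1]heptan-4-yl]-2,2-dimethylcyclohexyl}mercury F5, which can be purified from its C–Hg epimer. Br2 and LiBr in pyridine under O2 then replace mercury by bromine with retention and return to 12. This fallback does not remove the first risk (cation partition).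

Step 1 can suffer from competing ring metalation, Wurtz homocoupling and a modest yield. The fallback sets out from 1 and avoids carbanions. A Me2AlCl-promoted carbonyl-ene reaction with paraformaldehyde, selective for the isopropenyl group, gives 3-[(1S)-4-methylcyclohex-3-en-1-yl]but-3-en-1-ol F1. TsCl in pyridine gives 3-[(1S)-4-methylcyclohex-3-en-1-yl]but-3-en-1-yl 4-methylbenzenesulfonate F2. Coupling with vinylmagnesium bromide and catalytic Li2CuCl4 in THF comes back to 4.

Step 2 can give over-bromination of the 1,1-disubstituted alkene or incomplete facial and regiochemical control. The fallback sets out from 4. mCPBA with NaHCO3 in CH2Cl2 gives the ring epoxides (1R,4S,6S)-4-(hexa-1,5-dien-2-yl)-1-methyl-7-oxabicyclo[4.1.0]heptane F3 (oxygen cis to the side chain) and (1S,4S,6R)-4-(hexa-1,5-dien-2-yl)-1-methyl-7-oxabicyclo[4.1.0]heptane F4 in about equal amounts. Li2NiBr4 in THF at 0 °C opens only F3 quickly, by trans-diaxial SN2 attack of bromide at the secondary carbon, and this comes back to 6. The unreactive F4 is removed by chromatography, so this fallback gives at most half of the material.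

**Further compounds**

F1 | step 1 | 3-[(1S)-4-methylcyclohex-3-en-1-yl]but-3-en-1-ol | CC1=CC[C@H](CC1)C(=C)CCO
F2 | step 1 | 3-[(1S)-4-methylcyclohex-3-en-1-yl]but-3-en-1-yl 4-methylbenzenesulfonate | CC1=CC[C@H](CC1)C(=C)CCOS(=O)(=O)c2ccc(C)cc2
F3 | step 2 | (1R,4S,6S)-4-(hexa-1,5-dien-2-yl)-1-methyl-7-oxabicyclo[4.1.0]heptane | C[C@@]12CC[C@@H](C[C@@H]1O2)C(=C)CCC=C
F4 | step 2 | (1S,4S,6R)-4-(hexa-1,5-dien-2-yl)-1-methyl-7-oxabicyclo[4.1.0]heptane | C[C@]12CC[C@@H](C[C@H]1O2)C(=C)CCC=C
F5 | step 4 | bromo{(1S,4S)-4-[(1R,2R,4S)-2-bromo-1-methyl-7-oxabicyclo[2.2.1]heptan-4-yl]-2,2-dimethylcyclohexyl}mercury | C[C@]12CC[C@](O1)(C[C@H]2Br)[C@H]3CC[C@H]([Hg]Br)C(C)(C)C3
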